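## Retrosynthetic overview

1. Target ⇐ selective 14,15-diacetylation of the triol acid ⇐ anti-E2 opening of an 18,10-lactone; only H1 is antiperiplanar to C10–O, so the 1(10)-alkene and the C18 acid appear together.
2. Lactone ⇐ RuO4 oxidation of an 18,10-ether ⇐ one-flask cationic cascade on an acyclic epoxy-diene: ring A, then ring B (chair–chair), then 9→8 hydride shift, 10→9 methyl shift and capture of the C10 cation by the C18 oxygen.
3. Epoxy-diene ⇐ catalytic asymmetric Corey–Chaykovsky methylenation of a methyl ketone (sets C4, which relays to C5, C8 and C9 in the cascade); C13/C14 come from Sharpless epoxidation followed by invertive hydrolysis.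
4. C20 chain ⇐ farnesyl acetate (C15; terminal SeO2 oxidation, then bromide) + a four-carbon ketal Grignard reagent; C18 is the ylide methylene.
5. Ring order: A then B in a single step; the temporary oxolane/lactone ring is opened again in the elimination.

Numbering note: C1–C20 in the text are halimane/labdane positions (C18 = carboxyl carbon, C13–C15 = oxygenated tail).

Assumption: the (S)-BINOL-derived LaLi3 catalyst is taken to give the (S)-epoxide 11; if the sense of induction for this ketone proves opposite, the (R)-BINOL catalyst is used and nothing else changes.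

## Route

Step 1
Reactants: 1 (2E,6E)-3,7,11-trimethyldodeca-2,6,10-trien-1-yl acetate (farnesyl acetate)
Product: 2 (2E,6E,10E)-12-hydroxy-3,7,11-trimethyldodeca-2,6,10-trien-1-yl acetate
Conditions: SeO2 (10 mol%), t-BuOOH (2.5 equiv), salicylic acid (10 mol%), CH2Cl2, 0 °C to rt
Reagents that add atoms: tert-butyl hydroperoxide CC(C)(C)OO
Why: Catalytic SeO2 allylic oxidation (ene reaction, then [2,3]-shift) picks the (E)-methyl of the most electron-rich terminal alkene, the acetate-deactivated 2,3-alkene is spared, and no stereocentre is formed.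

Step 2
Reactants: 2 (2E,6E,10E)-12-hydroxy-3,7,11-trimethyldodeca-2,6,10-trien-1-yl acetate
Product: 3 (2E,6E,10E)-12-bromo-3,7,11-trimethyldodeca-2,6,10-trien-1-yl acetate
Conditions: CBr4, PPh3, CH2Cl2, −20 to 0 °C
Reagents that add atoms: carbon tetrabromide BrC(Br)(Br)Br
Why: Appel bromination converts the primary allylic alcohol to the bromide under neutral conditions without allylic transposition or loss of the (E)-geometry.

Step 3
Reactants: 3 (2E,6E,10E)-12-bromo-3,7,11-trimethyldodeca-2,6,10-trien-1-yl acetate; 4 2-(2-bromoethyl)-2-methyl-1,3-dioxolane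
Product: 7 (2E,6E,10E)-3,7,11-trimethyl-14-(2-methyl-1,3-dioxolan-2-yl)tetradeca-2,6,10-trien-1-ol, via Grignard reagent 5 (not isolated), via coupled acetate 6 (not isolated)
Conditions: 4, Mg, THF, 25 °C; then 3, Li2CuCl4 (3 mol%), THF, −78 to −20 °C; then MeOH, K2CO3, rt
Reagents that add atoms: none
Why: Kochi-type copper-catalysed sp3–sp3 cross-coupling of a Grignard reagent with a primary allylic bromide goes at the α-carbon with retention of the (E)-alkene and is far faster at −78 °C than attack on the acetate, which is then removed by base-catalysed transesterification in the same flask.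

Step 4
Reactants: 7 (2E,6E,10E)-3,7,11-trimethyl-14-(2-methyl-1,3-dioxolan-2-yl)tetradeca-2,6,10-trien-1-ol
Product: 8 [(2S,3S)-3-[(3E,7E)-4,8-dimethyl-11-(2-methyl-1,3-dioxolan-2-yl)undeca-3,7-dien-1-yl]-3-methyloxiran-2-yl]methanol
Conditions: Ti(OiPr)4 (10 mol%), L-(+)-diethyl tartrate (12 mol%), t-BuOOH (2 equiv), 4 Å MS, CH2Cl2, −20 °C
Reagents that add atoms: tert-butyl hydroperoxide CC(C)(C)OO
Why: Sharpless asymmetric epoxidation is hydroxyl-directed, so only the allylic alcohol alkene reacts, and the L-(+)-tartrate that turns geraniol into (2S,3S)-epoxygeraniol sets both tail stereocentres (C13 and C14).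

Step 5
Reactants: 8 [(2S,3S)-3-[(3E,7E)-4,8-dimethyl-11-(2-methyl-1,3-dioxolan-2-yl)undeca-3,7-dien-1-yl]-3-methyloxiran-2-yl]methanol
Product: 9 (6E,10E,14R,15S)-14,15,16-trihydroxy-6,10,14-trimethylhexadeca-6,10-dien-2-one
Conditions: HClO4 (0.2 M aq.), THF, 0 °C to rt
Reagents that add atoms: water O
Why: Acid-catalysed epoxide hydrolysis of a 3,3-disubstituted 2,3-epoxy alcohol puts water on the tertiary carbon with inversion (13S to 13R) while C14 keeps its C–O bond, and the dioxolane is cleaved by acetal hydrolysis in the same operation.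

Step 6
Reactants: 9 (6E,10E,14R,15S)-14,15,16-trihydroxy-6,10,14-trimethylhexadeca-6,10-dien-2-one
Product: 10 (2S,3R,6E,10E)-3,7,11-trimethyl-15-oxohexadeca-6,10-diene-1,2,3-triyl triacetate
Conditions: Ac2O (6 equiv), Et3N, DMAP (0.3 equiv), CH2Cl2, rt to 40 °C
Reagents that add atoms: acetic anhydride CC(=O)OC(C)=O
Why: DMAP-catalysed acylation acetylates the primary, secondary and tertiary hydroxyls; the tertiary acetate is needed so that O13 cannot capture the C8 cation in step 8.

Step 7
Reactants: 10 (2S,3R,6E,10E)-3,7,11-trimethyl-15-oxohexadeca-6,10-diene-1,2,3-triyl triacetate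
Product: 11 (2S,3R,6E,10E)-3,7,11-trimethyl-14-[(2S)-2-methyloxiran-2-yl]tetradeca-6,10-diene-1,2,3-triyl triacetate
Conditions: Me3S(O)I, NaH, THF; then 10, LaLi3[(S)-binaphthoxide]3 (5 mol%), (2,4,6-(MeO)3C6H2)3P=O (5 mol%), 5 Å MS, THF, rt
Reagents that add atoms: trimethylsulfoxonium iodide C[S+](C)(C)=O.[I-]
Why: Catalytic asymmetric Corey–Chaykovsky epoxidation of a methyl ketone, in which the heterobimetallic BINOLate catalyst tells methyl from the long chain and sets the quaternary C4 centre as (S), the ketone being more electrophilic toward the stabilised ylide than the acetates.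

Step 8
Reactants: 11 (2S,3R,6E,10E)-3,7,11-trimethyl-14-[(2S)-2-methyloxiran-2-yl]tetradeca-6,10-diene-1,2,3-triyl triacetate
Product: 14 (4S,5R,8R,9S,10R,13R,14S)-13,14,15-triacetoxy-18,10-epoxyhalimane, via labdan-8-yl cation 12 (not isolated), via haliman-10-yl cation 13 (not isolated)
Conditions: BF3·OEt2 (4 equiv), CH2Cl2, −78 °C, then slowly to −20 °C
Reagents that add atoms: none
Why: Proposed new method: BF3 opens the 2,2-disubstituted oxirane at its tertiary carbon with inversion as the C5=C10 alkene attacks anti to the C4–O bond (the C18H2–O arm must stay near the in-plane leaving oxygen and away from the axial C10 methyl, so it sits equatorial and the (S)-epoxide fixes C4 and, through the chair–chair transition state of the two (E)-alkenes, C5); the C8=C9 alkene closes ring B to cation 12, antiperiplanar 9→8 hydride and 10→9 methyl shifts (setting C8 and C9) give cation 13, and the C18 oxygen held 1,3 to C10 captures it on the face opposite the one the methyl left, while any C8 alkene from early proton loss is re-protonated and funnelled to the same ether; closest known reaction types are Lewis-acid epoxide-initiated polyene bicyclisation, the BF3·OEt2-induced 1,2-H/1,2-Me backbone shift with heteroatom capture at C10 used for aureol, and the acid-induced γ-lactonisation of dihydroabietic acid with 10→9 methyl migration.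

Step 9
Reactants: 14 (4S,5R,8R,9S,10R,13R,14S)-13,14,15-triacetoxy-18,10-epoxyhalimane
Product: 15 (4S,5R,8R,9S,10R,13R,14S)-13,14,15-triacetoxyhalimano-18,10-lactone
Conditions: RuCl3 hydrate (5 mol%), NaIO4 (4 equiv), CCl4/MeCN/H2O, rt
Reagents that add atoms: sodium periodate [Na+].[O-][I](=O)(=O)=O
Why: RuO4 oxidation of an ether α-methylene to the lactone; C18 is the only ether CH2 (the other ether carbon is quaternary), no alkene is left in the molecule, and no stereocentre is touched.

Step 10
Reactants: 15 (4S,5R,8R,9S,10R,13R,14S)-13,14,15-triacetoxyhalimano-18,10-lactone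
Product: 17 (4S,5S,8R,9S,13R,14S)-13,14,15-trihydroxyhalim-1(10)-en-18-oic acid, via lactone triol 16 (not isolated)
Conditions: KOtBu (10 equiv), 18-crown-6 (1 equiv), THF, rt then 65 °C; 1 M HCl work-up
Reagents that add atoms: none
Why: Proposed new method: tert-butoxide first strips the acetates by transesterification (16), and the rigid 6-oxabicyclo[3.2.1]octan-7-one then has only the axial H1 antiperiplanar to the C10–O bond (H5 is cis to the oxygen and C9 bears no hydrogen), so E2 elimination with the non-enolisable, sterically shielded carboxylate as leaving group can give only the 1(10)-alkene and frees the C18 acid; closest known reaction types are crown-ether/tert-butoxide E2 eliminations of hindered tertiary carboxylates and base-induced eliminative opening of lactones.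

Step 11
Reactants: 17 (4S,5S,8R,9S,13R,14S)-13,14,15-trihydroxyhalim-1(10)-en-18-oic acid
Product: 18 (4S,5S,8R,9S,13R,14S)-14,15-diacetoxy-13-hydroxyhalim-1(10)-en-18-oic acid (CNP0224606.1)
Conditions: Ac2O (5 equiv), pyridine, 0 °C to rt; aq. NaHCO3, then dilute HCl work-up
Reagents that add atoms: acetic anhydride CC(=O)OC(C)=O
Why: Acylation with Ac2O/pyridine without DMAP esterifies only the primary and secondary hydroxyls, leaves the tertiary C13 hydroxyl free, and the mixed anhydride of the hindered acid is hydrolysed on work-up.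

## Compound list

1 | (2E,6E)-3,7,11-trimethyldodeca-2,6,10-trien-1-yl acetate (farnesyl acetate) | CC(C)=CCC/C(C)=C/CC/C(C)=C/COC(C)=O | starting material
2 | (2E,6E,10E)-12-hydroxy-3,7,11-trimethyldodeca-2,6,10-trien-1-yl acetate | OC/C(C)=C/CC/C(C)=C/CC/C(C)=C/COC(C)=O | intermediate
3 | (2E,6E,10E)-12-bromo-3,7,11-trimethyldodeca-2,6,10-trien-1-yl acetate | BrC/C(C)=C/CC/C(C)=C/CC/C(C)=C/COC(C)=O | intermediate
4 | 2-(2-bromoethyl)-2-methyl-1,3-dioxolane | CC1(CCBr)OCCO1 | starting material
5 | [2-(2-methyl-1,3-dioxolan-2-yl)ethyl]magnesium bromide | CC1(CC[Mg]Br)OCCO1 | intermediate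
6 | (2E,6E,10E)-3,7,11-trimethyl-14-(2-methyl-1,3-dioxolan-2-yl)tetradeca-2,6,10-trien-1-yl acetate | CC1(CCC/C(C)=C/CC/C(C)=C/CC/C(C)=C/COC(C)=O)OCCO1 | intermediate
7 | (2E,6E,10E)-3,7,11-trimethyl-14-(2-methyl-1,3-dioxolan-2-yl)tetradeca-2,6,10-trien-1-ol | CC1(CCC/C(C)=C/CC/C(C)=C/CC/C(C)=C/CO)OCCO1 | intermediate
8 | [(2S,3S)-3-[(3E,7E)-4,8-dimethyl-11-(2-methyl-1,3-dioxolan-2-yl)undeca-3,7-dien-1-yl]-3-methyloxiran-2-yl]methanol | OC[C@@H]1O[C@@]1(C)CC/C=C(C)/CC/C=C(C)/CCCC2(C)OCCO2 | intermediate
9 | (6E,10E,14R,15S)-14,15,16-trihydroxy-6,10,14-trimethylhexadeca-6,10-dien-2-one | OC[C@H](O)[C@](C)(O)CC/C=C(C)/CC/C=C(C)/CCCC(C)=O | intermediate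
10 | (2S,3R,6E,10E)-3,7,11-trimethyl-15-oxohexadeca-6,10-diene-1,2,3-triyl triacetate | CC(=O)OC[C@H](OC(C)=O)[C@](C)(OC(C)=O)CC/C=C(C)/CC/C=C(C)/CCCC(C)=O | intermediate
11 | (2S,3R,6E,10E)-3,7,11-trimethyl-14-[(2S)-2-methyloxiran-2-yl]tetradeca-6,10-diene-1,2,3-triyl triacetate | CC(=O)OC[C@H](OC(C)=O)[C@](C)(OC(C)=O)CC/C=C(C)/CC/C=C(C)/CCC[C@@]1(C)CO1 | intermediate
12 | (4S,5S,9R,10S,13R,14S)-13,14,15-triacetoxy-18-hydroxylabdan-8-yl cation (oxygen carries BF3 in the flask) | CC(=O)OC[C@H](OC(C)=O)[C@](C)(OC(C)=O)CC[C@@H]1[C+](C)CC[C@@H]2[C@@](C)(CO)CCC[C@@]12C | intermediate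
13 | (4S,5S,8R,9R,13R,14S)-13,14,15-triacetoxy-18-hydroxyhaliman-10-yl cation (oxygen carries BF3 in the flask) | CC(=O)OC[C@H](OC(C)=O)[C@](C)(OC(C)=O)CC[C@@]1(C)[C@H](C)CC[C@@H]2[C@@](C)(CO)CCC[C+]12 | intermediate
14 | (4S,5R,8R,9S,10R,13R,14S)-13,14,15-triacetoxy-18,10-epoxyhalimane | CC(=O)OC[C@H](OC(C)=O)[C@](C)(OC(C)=O)CC[C@@]1(C)[C@H](C)CC[C@@H]2[C@]3(C)CCC[C@]12OC3 | intermediate
15 | (4S,5R,8R,9S,10R,13R,14S)-13,14,15-triacetoxyhalimano-18,10-lactone | CC(=O)OC[C@H](OC(C)=O)[C@](C)(OC(C)=O)CC[C@@]1(C)[C@H](C)CC[C@@H]2[C@]3(C)CCC[C@]12OC3=O | intermediate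
16 | (4S,5R,8R,9S,10R,13R,14S)-13,14,15-trihydroxyhalimano-18,10-lactone (potassium alkoxides in the flask) | OC[C@H](O)[C@](C)(O)CC[C@@]1(C)[C@H](C)CC[C@@H]2[C@]3(C)CCC[C@]12OC3=O | intermediate
17 | (4S,5S,8R,9S,13R,14S)-13,14,15-trihydroxyhalim-1(10)-en-18-oic acid | OC[C@H](O)[C@](C)(O)CC[C@]1(C)C2=CCC[C@](C)(C(=O)O)[C@H]2CC[C@H]1C | intermediate
18 | (4S,5S,8R,9S,13R,14S)-14,15-diacetoxy-13-hydroxyhalim-1(10)-en-18-oic acid (CNP0224606.1) | CC(=O)OC[C@H](OC(C)=O)[C@](C)(O)CC[C@]1(C)C2=CCC[C@](C)(C(=O)O)[C@H]2CC[C@H]1C | target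

## Count and risks

Total steps: 11. Longest linear sequence: 11 steps, from 1 to 18 (4 is bought and enters in step 3).

**Step 8 (cascade)** is the most likely to fail. The threats are Meinwald rearrangement of the epoxide, early proton loss at C8, and loss of the C5 configuration through a 5(10)-alkene. The fallback sets out from 11 and comes back at 14, separating ring formation from rearrangement. Compound 11 is cyclised with MeAlCl2 in CH2Cl2 at −94 °C, where the methyl–aluminium bond consumes the released proton and the reaction stops at the labdane stage. This gives (4S,5S,9R,10S,13R,14S)-13,14,15-triacetoxylabd-8(17)-en-18-ol F1 (its 7-ene isomer behaves the same way). Isolated F1 is then treated with BF3·OEt2 in CH2Cl2 from −50 to 0 °C, which protonates the alkene and runs the hydride shift, methyl shift and oxygen capture as a separate protic step to give 14.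

**Step 10 (E2 opening of the lactone)** is second. The carboxylate is a poor leaving group and prolonged strong base could move the alkene. The fallback sets out from 15 and comes back at 17, replacing base-driven E2 by Lewis-acid activation of the leaving group. Compound 15 is treated with Me3SiOTf and 2,6-di-tert-butylpyridine in CH2Cl2 from −78 to −40 °C; O-silylation turns the carboxylate into a neutral silyl ester leaving group and the hindered base removes the accessible H1. Aqueous work-up gives (4S,5S,8R,9S,13R,14S)-13,14,15-triacetoxyhalim-1(10)-en-18-oic acid F2, and K2CO3 in MeOH/H2O removes the acetates to give 17.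

**Step 7 (asymmetric epoxidation beside three acetates)** is third. The ylide may attack the esters, and the enantioselectivity for this ketone is not established. The fallback sets out from 7 and comes back at 11, making the head epoxide on an ester-free substrate and opening the tail epoxide without aqueous acid.
- Compound 7 is silylated (t-BuMe2SiCl, imidazole) to tert-butyl(dimethyl)silyl ether F3.
- PPTS in wet acetone frees the methyl ketone F4.
- The same LaLi3-BINOLate Corey–Chaykovsky reaction gives the (S)-epoxide silyl ether F5.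
- Bu4NF gives the epoxy allylic alcohol F6.
- Sharpless epoxidation with L-(+)-diethyl tartrate gives the bis-epoxide F7.
- Ti(OiPr)4 with acetic acid opens only the hydroxyl-directed tail epoxide at C13 with inversion to give the diol monoacetate F8.
- Ac2O/pyridine gives 11.

## Further compounds

F1 | step 8 | (4S,5S,9R,10S,13R,14S)-13,14,15-triacetoxylabd-8(17)-en-18-ol | CC(=O)OC[C@H](OC(C)=O)[C@](C)(OC(C)=O)CC[C@@H]1C(=C)CC[C@@H]2[C@@](C)(CO)CCC[C@@]12C
F2 | step 10 | (4S,5S,8R,9S,13R,14S)-13,14,15-triacetoxyhalim-1(10)-en-18-oic acid | CC(=O)OC[C@H](OC(C)=O)[C@](C)(OC(C)=O)CC[C@]1(C)C2=CCC[C@](C)(C(=O)O)[C@H]2CC[C@H]1C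
F3 | step 7 | tert-butyl(dimethyl){[(2E,6E,10E)-3,7,11-trimethyl-14-(2-methyl-1,3-dioxolan-2-yl)tetradeca-2,6,10-trien-1-yl]oxy}silane | CC1(CCC/C(C)=C/CC/C(C)=C/CC/C(C)=C/CO[Si](C)(C)C(C)(C)C)OCCO1
F4 | step 7 | (6E,10E,14E)-16-[(tert-butyldimethylsilyl)oxy]-6,10,14-trimethylhexadeca-6,10,14-trien-2-one | CC(=O)CCC/C(C)=C/CC/C(C)=C/CC/C(C)=C/CO[Si](C)(C)C(C)(C)C
F5 | step 7 | tert-butyl(dimethyl){[(2E,6E,10E)-3,7,11-trimethyl-14-[(2S)-2-methyloxiran-2-yl]tetradeca-2,6,10-trien-1-yl]oxy}silane | C[C@]1(CCC/C(C)=C/CC/C(C)=C/CC/C(C)=C/CO[Si](C)(C)C(C)(C)C)CO1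
F6 | step 7 | (2E,6E,10E)-3,7,11-trimethyl-14-[(2S)-2-methyloxiran-2-yl]tetradeca-2,6,10-trien-1-ol | C[C@]1(CCC/C(C)=C/CC/C(C)=C/CC/C(C)=C/CO)CO1
F7 | step 7 | [(2S,3S)-3-[(3E,7E)-4,8-dimethyl-11-[(2S)-2-methyloxiran-2-yl]undeca-3,7-dien-1-yl]-3-methyloxiran-2-yl]methanol | OC[C@@H]1O[C@@]1(C)CC/C=C(C)/CC/C=C(C)/CCC[C@@]2(C)CO2
F8 | step 7 | (2S,3R,6E,10E)-1,2-dihydroxy-3,7,11-trimethyl-14-[(2S)-2-methyloxiran-2-yl]tetradeca-6,10-dien-3-yl acetate | OC[C@H](O)[C@](C)(OC(C)=O)CC/C=C(C)/CC/C=C(C)/CCC[C@@]1(C)CO1
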